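## Retrosynthetic overview

1. The 14-membered carbocycle is closed last, by ring-closing metathesis across the enoate C=C of an acyclic triketone; all three ketones come from one oxidation of a triol.
2. Enoate arm: indium-mediated allylation of a lactol with methyl 2-(bromomethyl)acrylate. Isopropenyl arm: Ni-catalysed reductive acylation of an iodomethyl oxolane with the acid chloride of a hexenoic acid cut out of (S)-carvone.
3. The oxolane ring is made first, by gold-catalysed cyclisation of an α-hydroxyallene (allene axis → quaternary C–O centre); its ketone oxygen comes from hydroboration and is parked in a bridged lactone.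
4. Key bond (quaternary C–CH2): propargylic Johnson–Claisen [3,3] rearrangement (carbinol → allene axis); that carbinol is set by chelation-controlled reduction next to the bought centre of methyl (S)-glycerate acetonide.
5. Ring order: oxolane, then temporary bridged lactone, then the macrocycle.

Assumption: the SMILES defines the target as methyl (1S,5E,8S,12S)-1-methyl-3,10,13-trioxo-8-(prop-1-en-2-yl)-15-oxabicyclo[10.2.1]pentadec-5-ene-5-carboxylate, with stereocentres C1, C8 and C12.

## Route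

Step 1
Reactants: 1 (S)-(+)-carvone [(5S)-2-methyl-5-(prop-1-en-2-yl)cyclohex-2-en-1-one]
Product: 2 (1S,4S,6S)-1-methyl-4-(prop-1-en-2-yl)-7-oxabicyclo[4.1.0]heptan-2-one (epoxide trans to isopropenyl)
Conditions: 30% H2O2, NaOH (cat.), MeOH, 0 °C
Reagents that add atoms: hydrogen peroxide, OO
Why: Weitz–Scheffer nucleophilic epoxidation of the enone, in which the hydroperoxide anion adds anti to the isopropenyl group and the isolated alkene does not react, so a single trans epoxide forms whose two new centres are cut out again in step 2.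

Step 2
Reactants: 2 (1S,4S,6S)-1-methyl-4-(prop-1-en-2-yl)-7-oxabicyclo[4.1.0]heptan-2-one
Product: 3 (3S)-5-oxo-3-(prop-1-en-2-yl)pentanoic acid
Conditions: H5IO6 (3 equiv), THF/H2O, 0 °C → rt
Reagents that add atoms: periodic acid, OI(=O)(O)(O)(O)O; water, O
Why: Periodic acid opens the epoxide to the diol and cleaves it and the resulting 1,2-diketone (Malaprade-type glycol cleavage), which excises the methyl-bearing ring carbon as acetic acid and leaves the non-enolisable carvone stereocentre untouched.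

Step 3
Reactants: 3 (3S)-5-oxo-3-(prop-1-en-2-yl)pentanoic acid
Product: 4 (3S)-3-(prop-1-en-2-yl)hex-5-enoic acid
Conditions: MePPh3Br, KOtBu (3.2 equiv), THF, 0 °C → rt
Reagents that add atoms: methyltriphenylphosphonium bromide, C[P+](c1ccccc1)(c1ccccc1)c1ccccc1.[Br-]
Why: Wittig methylenation of the aldehyde (the carboxylate salt is inert to the ylide) gives the terminal alkene, and the stereocentre, being β to both carbonyl groups, cannot epimerise.

Step 4
Reactants: 5 methyl (4S)-2,2-dimethyl-1,3-dioxolane-4-carboxylate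
Product: 6 1-[(4S)-2,2-dimethyl-1,3-dioxolan-4-yl]but-2-yn-1-one
Conditions: 1-propynyllithium, BF3·OEt2, THF, −78 °C
Reagents that add atoms: 1-propynyllithium, [Li]C#CC
Why: BF3-promoted acylation of the lithium acetylide by the ester (Yamaguchi–Hirao ynone synthesis), in which the tetrahedral adduct survives at −78 °C so that only one alkynyl group is taken up and the α-stereocentre is not touched.

Step 5
Reactants: 6 1-[(4S)-2,2-dimethyl-1,3-dioxolan-4-yl]but-2-yn-1-one
Product: 7 (1R)-1-[(4S)-2,2-dimethyl-1,3-dioxolan-4-yl]but-2-yn-1-ol (anti diastereomer)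
Conditions: Zn(BH4)2, Et2O, −30 °C
Reagents that add atoms: none
Why: Chelation-controlled (Cram-chelate) 1,2-reduction in which zinc bridges the ketone and the α-oxygen of the dioxolane and hydride enters past the α-hydrogen, which sets the new carbinol centre anti to the bought C–O centre (1R, expected dr about 9:1).

Step 6
Reactants: 7 (1R)-1-[(4S)-2,2-dimethyl-1,3-dioxolan-4-yl]but-2-yn-1-ol
Product: 9 ethyl (aS,6R)-6,7-dihydroxy-3-methylhepta-3,4-dienoate, via allenoate acetonide 8 (not isolated)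
Conditions: MeC(OEt)3, EtCO2H (cat.), 140 °C; concentrate; then AcOH/THF/H2O (3:1:1), 45 °C
Reagents that add atoms: triethyl orthoacetate, CCOC(C)(OCC)OCC
Why: Propargylic Johnson–Claisen [3,3]-sigmatropic rearrangement of the mixed ketene acetal forms the C–CH2CO2Et bond at the methyl-bearing alkyne carbon on the face of the departing C–O bond, so the carbinol configuration is transferred completely to the allene axis (aS), after which aqueous acetic acid hydrolyses the acetonide.

Step 7
Reactants: 9 ethyl (aS,6R)-6,7-dihydroxy-3-methylhepta-3,4-dienoate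
Product: 10 ethyl 2-[(2S,5R)-5-(hydroxymethyl)-2-methyl-2,5-dihydrofuran-2-yl]acetate
Conditions: AuCl3 (2 mol %), THF, rt
Reagents that add atoms: none
Why: Gold-catalysed 5-endo cycloisomerisation of the α-hydroxyallene (anti oxyauration then protodeauration) transfers the axial chirality to the new quaternary C–O centre with the methyl group cis to CH2OH, and the primary hydroxyl does not compete because it would have to close a six-membered ring.

Step 8
Reactants: 10 ethyl 2-[(2S,5R)-5-(hydroxymethyl)-2-methyl-2,5-dihydrofuran-2-yl]acetate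
Product: 11 ethyl 2-[(2S,5R)-5-(iodomethyl)-2-methyl-2,5-dihydrofuran-2-yl]acetate
Conditions: I2, PPh3, imidazole, CH2Cl2, 0 °C → rt
Reagents that add atoms: iodine, II
Why: Appel-type iodination (Garegg–Samuelsson conditions) replaces the primary hydroxyl by iodide through SN2 attack on the alkoxyphosphonium ion without touching either stereocentre.

Step 9
Reactants: 11 ethyl 2-[(2S,5R)-5-(iodomethyl)-2-methyl-2,5-dihydrofuran-2-yl]acetate
Product: 14 (1R,5R,7R)-7-(iodomethyl)-5-methyl-2,6-dioxabicyclo[3.2.1]octan-3-one, via alkylborane 12 (not isolated), via hydroxy ester 13 (not isolated)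
Conditions: Sia2BH (from BH3·THF and 2-methylbut-2-ene), THF, 0 °C; 30% H2O2, aq. NaOAc, 0 °C → rt; then PPTS (cat.), toluene, 80 °C
Reagents that add atoms: hydrogen peroxide, OO
Why: Brown hydroboration–oxidation with the bulky borane puts boron and then oxygen on the ring carbon remote from the quaternary centre and on the face anti to CH2I, which is the face of the ester arm, so that acid-catalysed lactonisation closes the bridged lactone and thereby masks the new hydroxyl.

Step 10
Reactants: 14 (1R,5R,7R)-7-(iodomethyl)-5-methyl-2,6-dioxabicyclo[3.2.1]octan-3-one; 4 (3S)-3-(prop-1-en-2-yl)hex-5-enoic acid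
Product: 16 (1R,5R,7S)-5-methyl-7-[(4S)-2-oxo-4-(prop-1-en-2-yl)hept-6-en-1-yl]-2,6-dioxabicyclo[3.2.1]octan-3-one, via acid chloride 15 (not isolated)
Conditions: 4, (COCl)2, DMF (cat.), CH2Cl2, 0 °C → rt, concentrate; then 14, NiCl2·glyme (10 mol %), 4,4′-di-tert-butyl-2,2′-bipyridine (10 mol %), Mn powder (3 equiv), DMA, 0 °C → rt
Reagents that add atoms: none
Why: Nickel-catalysed reductive cross-electrophile coupling (Weix-type ketone synthesis), in which the acylnickel species formed from the acid chloride captures the primary alkyl radical released from the iodide, joins the two fragments as the ketone without touching the lactone, the alkenes or any stereocentre.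

Step 11
Reactants: 16 (1R,5R,7S)-5-methyl-7-[(4S)-2-oxo-4-(prop-1-en-2-yl)hept-6-en-1-yl]-2,6-dioxabicyclo[3.2.1]octan-3-one
Product: 17 (1R,5R,7S)-7-[(4S)-2-hydroxy-4-(prop-1-en-2-yl)hept-6-en-1-yl]-5-methyl-2,6-dioxabicyclo[3.2.1]octan-3-ol (lactol; epimer mixture at C3 of the bicycle and at C2 of the side chain)
Conditions: i-Bu2AlH (3.5 equiv), CH2Cl2, −78 °C
Reagents that add atoms: none
Why: i-Bu2AlH reduction stops at the lactol because the tetrahedral aluminate is stable at −78 °C and at the same time reduces the ketone, both new carbinol centres being inconsequential since they are oxidised in step 13.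

Step 12
Reactants: 17 (1R,5R,7S)-7-[(4S)-2-hydroxy-4-(prop-1-en-2-yl)hept-6-en-1-yl]-5-methyl-2,6-dioxabicyclo[3.2.1]octan-3-ol
Product: 18 methyl 4-hydroxy-5-[(2S,4R,5S)-4-hydroxy-5-[(4S)-2-hydroxy-4-(prop-1-en-2-yl)hept-6-en-1-yl]-2-methyloxolan-2-yl]-2-methylidenepentanoate (epimer mixture at the two open-chain carbinol carbons)
Conditions: In powder, methyl 2-(bromomethyl)acrylate, THF/H2O (1:1), rt
Reagents that add atoms: methyl 2-(bromomethyl)acrylate, COC(=O)C(=C)CBr
Why: Barbier-type indium-mediated allylation in water, in which the 2-(methoxycarbonyl)allylindium species adds to the aldehyde form of the lactol to give the homoallylic alcohol as an inconsequential epimer mixture.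

Step 13
Reactants: 18 methyl 4-hydroxy-5-[(2S,4R,5S)-4-hydroxy-5-[(4S)-2-hydroxy-4-(prop-1-en-2-yl)hept-6-en-1-yl]-2-methyloxolan-2-yl]-2-methylidenepentanoate
Product: 19 methyl 2-methylidene-5-[(2S,5S)-2-methyl-4-oxo-5-[(4S)-2-oxo-4-(prop-1-en-2-yl)hept-6-en-1-yl]oxolan-2-yl]-4-oxopentanoate
Conditions: Dess–Martin periodinane (4.5 equiv), CH2Cl2, 0 °C → rt
Reagents that add atoms: none
Why: Dess–Martin oxidation turns the three secondary alcohols into the three ketones under non-basic conditions, so the oxolane C5 centre (now α to a ketone) and the β,γ-unsaturated keto ester are not isomerised.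

Step 14
Reactants: 19 methyl 2-methylidene-5-[(2S,5S)-2-methyl-4-oxo-5-[(4S)-2-oxo-4-(prop-1-en-2-yl)hept-6-en-1-yl]oxolan-2-yl]-4-oxopentanoate
Product: 20 methyl (1S,5E,8S,12S)-1-methyl-3,10,13-trioxo-8-(prop-1-en-2-yl)-15-oxabicyclo[10.2.1]pentadec-5-ene-5-carboxylate (target)
Conditions: second-generation Hoveyda–Grubbs catalyst RuCl2(SIMes)(=CH–C6H4–2-OiPr) (SIMes = 1,3-dimesitylimidazolidin-2-ylidene, 10 mol %), 1,4-benzoquinone (20 mol %), toluene (1 mM), 80 °C
Reagents that add atoms: none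
Why: Ring-closing olefin metathesis at high dilution joins the acrylate and the terminal vinyl group with loss of ethene, the 1,1-disubstituted isopropenyl group being inert, and the trisubstituted enoate forms as the thermodynamically preferred E isomer as in methacrylate cross-metathesis.

## Compound list

1 | (S)-(+)-carvone, (5S)-2-methyl-5-(prop-1-en-2-yl)cyclohex-2-en-1-one | CC1=CC[C@@H](CC1=O)C(C)=C | starting material
2 | (1S,4S,6S)-1-methyl-4-(prop-1-en-2-yl)-7-oxabicyclo[4.1.0]heptan-2-one | CC(=C)[C@@H]1CC(=O)[C@@]2(C)O[C@H]2C1 | intermediate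
3 | (3S)-5-oxo-3-(prop-1-en-2-yl)pentanoic acid | OC(=O)C[C@H](CC=O)C(C)=C | intermediate
4 | (3S)-3-(prop-1-en-2-yl)hex-5-enoic acid | OC(=O)C[C@H](CC=C)C(C)=C | intermediate
5 | methyl (4S)-2,2-dimethyl-1,3-dioxolane-4-carboxylate | COC(=O)[C@@H]1COC(C)(C)O1 | starting material
6 | 1-[(4S)-2,2-dimethyl-1,3-dioxolan-4-yl]but-2-yn-1-one | CC#CC(=O)[C@@H]1COC(C)(C)O1 | intermediate
7 | (1R)-1-[(4S)-2,2-dimethyl-1,3-dioxolan-4-yl]but-2-yn-1-ol | CC#C[C@@H](O)[C@@H]1COC(C)(C)O1 | intermediate
8 | ethyl (aS)-5-[(4R)-2,2-dimethyl-1,3-dioxolan-4-yl]-3-methylpenta-3,4-dienoate (P allene) | CCOC(=O)CC(C)=[C@@]=C[C@@H]1COC(C)(C)O1 | intermediate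
9 | ethyl (aS,6R)-6,7-dihydroxy-3-methylhepta-3,4-dienoate (P allene) | CCOC(=O)CC(C)=[C@@]=C[C@@H](O)CO | intermediate
10 | ethyl 2-[(2S,5R)-5-(hydroxymethyl)-2-methyl-2,5-dihydrofuran-2-yl]acetate | CCOC(=O)C[C@@]1(C)C=C[C@H](CO)O1 | intermediate
11 | ethyl 2-[(2S,5R)-5-(iodomethyl)-2-methyl-2,5-dihydrofuran-2-yl]acetate | CCOC(=O)C[C@@]1(C)C=C[C@H](CI)O1 | intermediate
12 | ethyl 2-[(2R,4R,5R)-4-[bis(3-methylbutan-2-yl)boranyl]-5-(iodomethyl)-2-methyloxolan-2-yl]acetate | CCOC(=O)C[C@@]1(C)C[C@@H](B(C(C)C(C)C)C(C)C(C)C)[C@H](CI)O1 | intermediate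
13 | ethyl 2-[(2R,4R,5R)-4-hydroxy-5-(iodomethyl)-2-methyloxolan-2-yl]acetate | CCOC(=O)C[C@@]1(C)C[C@@H](O)[C@H](CI)O1 | intermediate
14 | (1R,5R,7R)-7-(iodomethyl)-5-methyl-2,6-dioxabicyclo[3.2.1]octan-3-one | O=C1C[C@@]2(C)C[C@@H](O1)[C@H](CI)O2 | intermediate
15 | (3S)-3-(prop-1-en-2-yl)hex-5-enoyl chloride | ClC(=O)C[C@H](CC=C)C(C)=C | intermediate
16 | (1R,5R,7S)-5-methyl-7-[(4S)-2-oxo-4-(prop-1-en-2-yl)hept-6-en-1-yl]-2,6-dioxabicyclo[3.2.1]octan-3-one | O=C1C[C@@]2(C)C[C@@H](O1)[C@H](CC(=O)C[C@H](CC=C)C(C)=C)O2 | intermediate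
17 | (1R,5R,7S)-7-[(4S)-2-hydroxy-4-(prop-1-en-2-yl)hept-6-en-1-yl]-5-methyl-2,6-dioxabicyclo[3.2.1]octan-3-ol (epimer mixture at the lactol and side-chain carbinol carbons) | OC1C[C@@]2(C)C[C@@H](O1)[C@H](CC(O)C[C@H](CC=C)C(C)=C)O2 | intermediate
18 | methyl 4-hydroxy-5-[(2S,4R,5S)-4-hydroxy-5-[(4S)-2-hydroxy-4-(prop-1-en-2-yl)hept-6-en-1-yl]-2-methyloxolan-2-yl]-2-methylidenepentanoate (epimer mixture at the two open-chain carbinols) | COC(=O)C(=C)CC(O)C[C@@]1(C)C[C@@H](O)[C@H](CC(O)C[C@H](CC=C)C(C)=C)O1 | intermediate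
19 | methyl 2-methylidene-5-[(2S,5S)-2-methyl-4-oxo-5-[(4S)-2-oxo-4-(prop-1-en-2-yl)hept-6-en-1-yl]oxolan-2-yl]-4-oxopentanoate | COC(=O)C(=C)CC(=O)C[C@@]1(C)CC(=O)[C@H](CC(=O)C[C@H](CC=C)C(C)=C)O1 | intermediate
20 | methyl (1S,5E,8S,12S)-1-methyl-3,10,13-trioxo-8-(prop-1-en-2-yl)-15-oxabicyclo[10.2.1]pentadec-5-ene-5-carboxylate | C=C(C)[C@H]1C/C=C(/C(=O)OC)CC(=O)C[C@@]2(C)CC(=O)[C@H](CC(=O)C1)O2 | target

## Step count and risks

Total step count: 14 (steps 1–3 for the carvone fragment, steps 4–14 for the main line).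
Longest linear sequence: 11 steps (steps 4–14, from 5 to 20).

Step 9 (hydroboration and lactonisation). If the hydroxyl is delivered to the other ring face, lactone 14 cannot form. The route then sets out from hydroxy ester 13 in the form of its C4 epimer. TBSOTf and 2,6-lutidine give silyl ether F1, and the nickel coupling of step 10 with 15 gives keto ester F2. i-Bu2AlH (2.2 equiv, −78 °C) gives hydroxy aldehyde F3, and the indium allylation of step 12 gives diol F4. HF·pyridine gives triol F5 (the C4 epimer of 18), and the oxidation of step 13 brings it back to the route at 19.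

Step 10 (nickel-catalysed reductive acylation). If radical side reactions or low conversion intervene, the same bond is made by a two-electron Fukuyama coupling. Setting out from 4 and 14, the acid gives thioester F6 (EtSH, DCC, DMAP) and the iodide gives alkylzinc iodide F7 (Zn dust, LiCl, THF, 25 °C). PdCl2(PPh3)2 (5 mol %) couples them to give 16, where the route is rejoined.

Step 14 (macrocyclic metathesis). If triketone 19 oligomerises or its exocyclic alkene migrates into conjugation before ring closure, the ring is closed one oxidation level earlier. Setting out from triol 18, the same ruthenium catalyst (CH2Cl2, 1 mM, 40 °C) gives macrocyclic triol F8, and Dess–Martin oxidation of its three carbinols then gives 20 directly.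

## Further compounds

F1 | step 9 | ethyl 2-[(2R,4S,5R)-4-[(tert-butyldimethylsilyl)oxy]-5-(iodomethyl)-2-methyloxolan-2-yl]acetate | CCOC(=O)C[C@@]1(C)C[C@H](O[Si](C)(C)C(C)(C)C)[C@H](CI)O1
F2 | step 9 | ethyl 2-[(2R,4S,5S)-4-[(tert-butyldimethylsilyl)oxy]-2-methyl-5-[(4S)-2-oxo-4-(prop-1-en-2-yl)hept-6-en-1-yl]oxolan-2-yl]acetate | CCOC(=O)C[C@@]1(C)C[C@H](O[Si](C)(C)C(C)(C)C)[C@H](CC(=O)C[C@H](CC=C)C(C)=C)O1
F3 | step 9 | 2-[(2R,4S,5S)-4-[(tert-butyldimethylsilyl)oxy]-5-[(4S)-2-hydroxy-4-(prop-1-en-2-yl)hept-6-en-1-yl]-2-methyloxolan-2-yl]acetaldehyde | O=CC[C@@]1(C)C[C@H](O[Si](C)(C)C(C)(C)C)[C@H](CC(O)C[C@H](CC=C)C(C)=C)O1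
F4 | step 9 | methyl 5-[(2S,4S,5S)-4-[(tert-butyldimethylsilyl)oxy]-5-[(4S)-2-hydroxy-4-(prop-1-en-2-yl)hept-6-en-1-yl]-2-methyloxolan-2-yl]-4-hydroxy-2-methylidenepentanoate | COC(=O)C(=C)CC(O)C[C@@]1(C)C[C@H](O[Si](C)(C)C(C)(C)C)[C@H](CC(O)C[C@H](CC=C)C(C)=C)O1
F5 | step 9 | methyl 4-hydroxy-5-[(2S,4S,5S)-4-hydroxy-5-[(4S)-2-hydroxy-4-(prop-1-en-2-yl)hept-6-en-1-yl]-2-methyloxolan-2-yl]-2-methylidenepentanoate | COC(=O)C(=C)CC(O)C[C@@]1(C)C[C@H](O)[C@H](CC(O)C[C@H](CC=C)C(C)=C)O1
F6 | step 10 | S-ethyl (3S)-3-(prop-1-en-2-yl)hex-5-enethioate | CCSC(=O)C[C@H](CC=C)C(C)=C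
F7 | step 10 | {[(1R,5R,7R)-5-methyl-3-oxo-2,6-dioxabicyclo[3.2.1]octan-7-yl]methyl}zinc iodide | O=C1C[C@@]2(C)C[C@@H](O1)[C@H](C[Zn]I)O2
F8 | step 14 | methyl (1S,5E,8S,12S,13R)-3,10,13-trihydroxy-1-methyl-8-(prop-1-en-2-yl)-15-oxabicyclo[10.2.1]pentadec-5-ene-5-carboxylate (epimer mixture at C3 and C10) | C=C(C)[C@H]1C/C=C(/C(=O)OC)CC(O)C[C@@]2(C)C[C@@H](O)[C@H](CC(O)C1)O2
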